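Compound numbers 1–24 are fixed by the steps below and used throughout. Labdane numbering (C1–C20) is used for the decalin compounds and, for tracking, for the atoms of their monocyclic precursors; β is the face of the C10 methyl group.

## Analysis of the target

The target, (13Z)-18-acetoxy-3-oxo-5β-labda-8(17),13-dien-15-oic acid (24), is a decalin (ring A: C1–C5 and C10; ring B: C5–C10). It carries a C3 ketone, a quaternary C4 with the C19 methyl and the C18 acetoxymethyl group, the angular C20 methyl on C10, an exocyclic C8=C17 methylene, and on C9 a chain C11–C15 that ends in a (Z)-3-methylalk-2-enoic acid (C16 is the methyl on C13). The four stereocentres are contiguous, (4R,5S,9S,10R): H5, the C10 methyl, the C4 methyl and the C9 chain lie on the β face and the acetoxymethyl group on the α face. The ring fusion is therefore cis, which is unusual for a labdane and rules out polyene-cyclisation logic. Sensitive groups are the exocyclic alkene (moves into the ring under acid), the (Z)-enoate (can lose its geometry by γ-deprotonation), the C3/C18 aldol unit (retro-aldol loss of formaldehyde under base while the alcohol is free) and the acetate beside the acid, which forbids a final saponification. The hard points are the two quaternary carbons, the C9 centre next to quaternary C10, and the C8 methylene, whose usual source, olefination of a C8 ketone flanked by C9, is hindered and endangers C9. The strategy rests on ring B: C17=C8–C9–C11, with unsaturation placed at C11=C12, is a 1,4-diene, the retron of an Alder-ene reaction between a C8≡C17 alkyne and a C9=C11 alkene. Forming C8–C9 this way closes ring B, makes the methylene without a ketone, sets C9, and leaves C11–C13 as an enoate from which the chain is grown.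

## Retrosynthetic reasoning

**24 from 23.** The acid is freed last from allyl ester 23. An ordinary alkyl ester would need hydroxide in the presence of the primary acetate; the allyl group leaves under neutral zerovalent-palladium conditions that touch neither the acetate nor the alkenes.

**23 back to 19.** The quaternary C4 is cut at C4–C19 and C4–C18. Both bonds are α to the C3 ketone, so enolate chemistry builds them: 19 is formylated to 20, methylated to 21, the aldehyde is reduced to 22 and acetylated to 23. The formyl group comes first for two reasons: it directs and activates the second alkylation, and the group that arrives second (methyl) should enter from the convex β face, which is where the target has it. The cis ring fusion is relied on to steer enolisation of 19 toward C4 and not C2.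

**19 back to 12.** Ketone 19 is the unmasked dioxolane 18. The side chain is cut at C13–C16 (syn addition of a methyl cuprate to ynoate 17, which fixes the Z geometry), at C14–C15 (acylation of acetylide 16, made from alkyne 15) and at C13≡C14 (one-carbon homologation of aldehyde 14). Aldehyde 14 comes from ester 13, the conjugate-reduction product of dienoate 12. The trisubstituted alkene is the only stereogenic alkene of the target, and carbometalation of an ynoate is the dependable way to set it; the ester of 12 differentiates C11=C12 from the C8=C17 methylene for the reduction.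

**12 from 11 (key disconnection).** The C8–C9 bond is cut to give enyne 11, a cis-1,2-disubstituted cyclohexane with a but-3-ynyl arm on C5 and a (Z)-alkenyl ester arm on quaternary C10. This is the only cut that produces the methylene and the C9 centre together and needs no C8 carbonyl. The forward reaction must add C8 to C9 on the correct face and eliminate toward C12.

**11 back to 7 and 8.** The dioxolane of 11 is the protected form of the silyl enol ether in 10, the methyl ester of acid 9. The C9=C11 alkene of 9 is cut by a Z-selective Wittig reaction between aldehyde 7 and the ylide from phosphonium salt 8, which brings in C11–C13 in one piece.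

**7 from 5 and 6.** Ring A is cut at C5–C10 and C1–C2 by a Diels–Alder reaction between siloxy diene 5 and methacrolein 6. Both stereocentres of 11 (C5 and quaternary C10) are set in this one catalytic, enantioselective step, and the C3 oxygen arrives as a regiodefined enol ether.

**5 back to 1 and 2.** Diene 5 is the silyl dienol ether of enone 4, which comes from pent-4-yn-1-ol 1 by oxidation to aldehyde 3 and Wittig reaction with ylide 2.

## Alternatives that were turned down

**Alternative 1: anionic oxy-Cope rearrangement.** The disconnection is C1–C10 of ring A. A bridged bicyclo[2.2.2]octenyl vinyl carbinol, built from an aryl methyl ether, would rearrange as its potassium alkoxide, breaking C3–C8 and forming C1–C10, to give the cis-decalin A1 with a C3 ketone and a C8 methyl enol ether.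
- For: the [3,3] shift enforces the cis fusion, and C4 is already quaternary before ring A forms. On the C4 problem this alternative is stronger than the chosen route, which has to alkylate C4 late.
- Against: the absolute configuration must come from a cycloaddition of an electron-rich cyclohexadiene with a ketene equivalent, for which a dependable catalytic asymmetric version is lacking. A1 also delivers C8 as a masked ketone and C9 as an unsubstituted carbon. The side chain would have to be alkylated onto C9, the hindered α-carbon beside quaternary C10, with control of C9, and the C8 ketone then methylenated next to that epimerisable centre.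
- Comparison: the chosen strategy makes the methylene and C9 in the ring-closing event itself, and needs fewer steps after the bicycle is formed.

**Alternative 2: intramolecular Diels–Alder reaction of a decatriene.** The disconnection is C3–C4 and C5–C10, both rings at once. A (Z)-2-methyl enoate (C4=C5) would add across the diene C10=C1–C2=C3, thermally or with an aluminium Lewis acid, to give the octalin A2.
- For: it is the most convergent ring construction, with two rings and C4, C5 and C10 from an acyclic chain in one step. The Z geometry of the dienophile is transcribed directly into C4, which is more secure than an enolate alkylation.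
- Against: the cycloaddition joins a fully substituted diene terminus (C10) to a dienophile that becomes quaternary at C4, a very crowded transition state. The cis fusion depends on the orientation of a four-atom tether, which is not reliably controlled, and the absolute configuration hangs on a single remote silyloxy centre at C8. A2 has no oxygen at C3, so an allylic oxidation and alkene reduction are needed, and C8/C9 again call for ketone alkylation and olefination.
- Comparison: the chosen route uses two ring-forming steps instead of one, but each has a defined stereochemical rationale, and the C8/C9 functionality arises directly.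

**Alternative 3: desymmetrising Michael closure onto a cyclohexadienone.** The disconnection is C5–C6 of ring B. A bis(sulfonyl)methyl carbanion at C6 would add to C5 of one enone arm of a prochiral 4,4-disubstituted cyclohexadienone under a bifunctional cinchona urea catalyst, giving the cis-fused enone A3.
- For: one catalytic step sets C5 and C10, the cis fusion is geometrically enforced, the dienone comes from a simple phenol, and the C3 carbonyl is native. In enantiocontrol and in step count to the bicycle it is at least as good as the cycloaddition of the chosen route.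
- Against: the two sulfonyl groups are auxiliary atoms that must be removed reductively beside a ketone, and C1=C2 must be reduced. Ring B again arrives with a C8 carbonyl and an unsubstituted C9, so C9 alkylation beside C10 and methylenation of the hindered C8 ketone remain. C4 still has to be built as in the chosen route.
- Comparison: the chosen strategy spends its key step on exactly the part that A3 leaves open.

Key step: step 7

Assumption: in step 3 the sense of induction is taken from the formyl C–H···O binding model of oxazaborolidinium–enal complexes, under which the (S)-configured catalyst exposes the Re face of C2 of 6; if the opposite sense were found, the (R)-configured catalyst would be used.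

**Step 1**
Reactants: 1 pent-4-yn-1-ol; 2 1-(triphenyl-λ5-phosphanylidene)propan-2-one
Product: 4 (3E)-oct-3-en-7-yn-2-one, via pent-4-ynal 3 (not isolated)
Conditions: (COCl)2, Me2SO, CH2Cl2, −78 °C; Et3N, −78 → 0 °C; then 2, rt
Reagents that add atoms: none
Why: Swern oxidation gives the volatile aldehyde 3, which is trapped in the same flask by a Wittig reaction with the keto-stabilised ylide 2; stabilised ylides give the E-enone, and the terminal alkyne is inert to both stages.

**Step 2**
Reactants: 4 (3E)-oct-3-en-7-yn-2-one
Product: 5 triisopropyl{[(3E)-octa-1,3-dien-7-yn-2-yl]oxy}silane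
Conditions: i-Pr3SiOTf, Et3N, CH2Cl2, 0 °C
Reagents that add atoms: triisopropylsilyl trifluoromethanesulfonate, CC(C)[Si](OS(=O)(=O)C(F)(F)F)(C(C)C)C(C)C
Why: Soft enolisation of a methyl enone with a silyl triflate and a tertiary amine removes a methyl proton (cross-conjugated kinetic enolate) and should give the 2-siloxy-1,3-diene with the E-alkene untouched; triethylamine is too weak to metalate the alkyne.

**Step 3**
Reactants: 5 triisopropyl{[(3E)-octa-1,3-dien-7-yn-2-yl]oxy}silane; 6 2-methylprop-2-enal (methacrolein)
Product: 7 (1S,2R)-2-(but-3-yn-1-yl)-1-methyl-4-[(triisopropylsilyl)oxy]cyclohex-3-ene-1-carbaldehyde (formyl cis to butynyl)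
Conditions: (S)-1-(2-methylphenyl)-3,3-diphenyltetrahydro-1H,3H-pyrrolo[1,2-c][1,3,2]oxazaborole (20 mol %), Tf2NH (17 mol %), CH2Cl2, −78 → −40 °C
Reagents that add atoms: none
Why: Enantioselective Diels–Alder reaction of an α-substituted acrolein under a chiral oxazaborolidinium Lewis acid; the siloxy group (para rule) and the alkyl terminus (ortho rule) both direct C10 to C5 and C1 to C2. The complexed formyl group should take the endo position over the (E)-diene, as α-substituted acroleins do with other (E)-1-substituted 3-siloxy dienes, which places formyl and butynyl cis. The catalyst screens the Si face of C2 of 6, so the diene adds to the Re face, fixing C10 as S and, through the endo geometry, C5 as R.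

**Step 4**
Reactants: 7 (1S,2R)-2-(but-3-yn-1-yl)-1-methyl-4-[(triisopropylsilyl)oxy]cyclohex-3-ene-1-carbaldehyde; 8 (2-carboxyethyl)triphenylphosphonium bromide
Product: 9 (3Z)-4-{(1R,2R)-2-(but-3-yn-1-yl)-1-methyl-4-[(triisopropylsilyl)oxy]cyclohex-3-en-1-yl}but-3-enoic acid
Conditions: 8 (2.5 equiv), NaN(SiMe3)2 (4.8 equiv), THF, 0 °C; then 7, −78 °C → rt; aq. NaH2PO4, 0 °C
Reagents that add atoms: none
Why: Wittig olefination with the non-stabilised carboxylate ylide made from 8 and just under two equivalents of base, so that no free amide is left to metalate the alkyne; lithium-free conditions should give the Z-alkene. Aldehyde 7 has no α-hydrogen and cannot enolise or epimerise, and the silyl enol ether tolerates the base and the brief buffered work-up.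

**Step 5**
Reactants: 9 (3Z)-4-{(1R,2R)-2-(but-3-yn-1-yl)-1-methyl-4-[(triisopropylsilyl)oxy]cyclohex-3-en-1-yl}but-3-enoic acid
Product: 10 methyl (3Z)-4-{(1R,2R)-2-(but-3-yn-1-yl)-1-methyl-4-[(triisopropylsilyl)oxy]cyclohex-3-en-1-yl}but-3-enoate
Conditions: Me3SiCHN2, MeOH/toluene, 0 °C
Reagents that add atoms: trimethylsilyldiazomethane, C[Si](C)(C)C=[N+]=[N-]
Why: Esterification of a carboxylic acid with a diazoalkane proceeds without added base or strong acid, so the β,γ-alkene should not move into conjugation and the silyl enol ether survives.

**Step 6**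
Reactants: 10 methyl (3Z)-4-{(1R,2R)-2-(but-3-yn-1-yl)-1-methyl-4-[(triisopropylsilyl)oxy]cyclohex-3-en-1-yl}but-3-enoate
Product: 11 methyl (3Z)-4-[(7R,8S)-7-(but-3-yn-1-yl)-8-methyl-1,4-dioxaspiro[4.5]decan-8-yl]but-3-enoate
Conditions: HOCH2CH2OH (10 equiv), (±)-camphor-10-sulfonic acid (10 mol %), 4 Å molecular sieves, CH2Cl2, rt
Reagents that add atoms: ethane-1,2-diol, OCCO
Why: Acid-catalysed ketal formation from an enol ether: protonation at C4 gives a silyloxocarbenium ion, which the diol captures; loss of silanol and ring closure give the dioxolane without forming water. The ester, the Z-alkene and the alkyne are inert at room temperature, and C5 and C10 are not enolisable.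

**Step 7**
Reactants: 11 methyl (3Z)-4-[(7R,8S)-7-(but-3-yn-1-yl)-8-methyl-1,4-dioxaspiro[4.5]decan-8-yl]but-3-enoate
Product: 12 methyl (11E)-3,3-(ethylenedioxy)-14,15,16,18,19-pentanor-5β-labda-8(17),11-dien-13-oate (cis-decalin; 5β-H; 9α-H; 10β-methyl)
Conditions: Pd(OAc)2 (5 mol %), N,N′-bis(benzylidene)ethylenediamine (6 mol %), benzene, 60–70 °C
Reagents that add atoms: none
Why: Palladium-catalysed Alder-ene cycloisomerisation of a 1,7-enyne; the closest known reaction type is the Pd(OAc)2–diimine cycloisomerisation of 1,6- and 1,7-enynes to 1,4-dienes. A hydridopalladium acetate (divalent palladium) formed in situ adds syn across C8≡C17 with palladium on the internal carbon C8; the vinylpalladium inserts C9=C11 in a 6-exo-trig syn carbopalladation that forms C8–C9 and closes ring B, and syn β-hydride elimination of a C12 hydrogen gives the (E)-enoate and returns the hydride (a palladacyclopentene pathway would give the same product). The new centre C9 is controlled by the ring A chair: the butynyl arm stays equatorial because in the other chair it would be syn-axial to a dioxolane oxygen on C3, so the alkenyl arm is axial and ring B should close through a chair with C11 pseudo-equatorial. That arrangement puts C11 cis to the C10 methyl, whereas the other orientation would set C11 syn-axial to C4. The step needs Markovnikov hydropalladation (secured by the terminal alkyne), 6-exo and not 7-endo closure (secured by the tether length and helped by quaternary C10), and elimination toward C12 and not toward the C9 hydrogen (the C12 hydrogens are activated by the ester and lead to the conjugated alkene). The diimine ligand restrains alkyne oligomerisation and makes six-membered ring formation practical, and the neutral medium leaves the dioxolane and the new exocyclic alkene in place.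

**Step 8**
Reactants: 12 methyl (11E)-3,3-(ethylenedioxy)-14,15,16,18,19-pentanor-5β-labda-8(17),11-dien-13-oate
Product: 13 methyl 3,3-(ethylenedioxy)-14,15,16,18,19-pentanor-5β-labd-8(17)-en-13-oate
Conditions: [(Ph3P)CuH]6 (0.4 equiv), H2O (2 equiv), THF/benzene, rt
Reagents that add atoms: none
Why: Conjugate reduction by a phosphine copper hydride: hydride adds to C11 and water protonates the copper enolate. The isolated 1,1-disubstituted alkene and the ketal are not reduced, and the neutral conditions avoid shifting the skipped diene through the acidic C9 hydrogen.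

**Step 9**
Reactants: 13 methyl 3,3-(ethylenedioxy)-14,15,16,18,19-pentanor-5β-labd-8(17)-en-13-oate
Product: 14 3,3-(ethylenedioxy)-14,15,16,18,19-pentanor-5β-labd-8(17)-en-13-al
Conditions: i-Bu2AlH (1.1 equiv), CH2Cl2, −78 °C; MeOH, then aq. potassium sodium tartrate
Reagents that add atoms: none
Why: Partial reduction of a methyl ester with a dialkylaluminium hydride stops at the tetrahedral aluminium hemiacetal at −78 °C, which releases the aldehyde on work-up.

**Step 10**
Reactants: 14 3,3-(ethylenedioxy)-14,15,16,18,19-pentanor-5β-labd-8(17)-en-13-al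
Product: 15 3,3-(ethylenedioxy)-15,16,18,19-tetranor-5β-labd-8(17)-en-13-yne
Conditions: dimethyl (1-diazo-2-oxopropyl)phosphonate, K2CO3, MeOH, 0 °C → rt
Reagents that add atoms: dimethyl (1-diazo-2-oxopropyl)phosphonate, CC(=O)C(=[N+]=[N-])P(=O)(OC)OC
Why: Ohira–Bestmann (Seyferth–Gilbert) homologation: the diazomethylphosphonate anion formed by methanolysis adds to the aldehyde, and the alkylidene carbene rearranges to the terminal alkyne, adding C14. Carbonate in methanol harms neither the ketal nor the alkene.

**Step 11**
Reactants: 15 3,3-(ethylenedioxy)-15,16,18,19-tetranor-5β-labd-8(17)-en-13-yne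
Product: 17 allyl 3,3-(ethylenedioxy)-16,18,19-trinor-5β-labd-8(17)-en-13-yn-15-oate, via lithium acetylide 16 (not isolated)
Conditions: n-BuLi (1.05 equiv), THF, −78 °C; then ClCO2CH2CH=CH2, −78 → −40 °C
Reagents that add atoms: allyl chloroformate, C=CCOC(Cl)=O
Why: Deprotonation of the terminal alkyne and C-acylation of the acetylide with a chloroformate; the allyl ester is chosen so that the acid can later be freed without hydroxide.

**Step 12**
Reactants: 17 allyl 3,3-(ethylenedioxy)-16,18,19-trinor-5β-labd-8(17)-en-13-yn-15-oate
Product: 18 allyl (13Z)-3,3-(ethylenedioxy)-18,19-dinor-5β-labda-8(17),13-dien-15-oate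
Conditions: Me2CuLi (1.5 equiv; from CuI and MeLi), THF, −78 °C; then MeOH, −78 °C
Reagents that add atoms: lithium dimethylcuprate, [Li+].C[Cu-]C
Why: Syn carbocupration (conjugate addition) of a dialkylcuprate to an ynoate; cold protonation keeps the kinetic geometry, with the new methyl cis to H14 and the C12 chain cis to the ester, which is the 13Z alkene. At −78 °C the ynoate reacts far faster than the allylic ester.

**Step 13**
Reactants: 18 allyl (13Z)-3,3-(ethylenedioxy)-18,19-dinor-5β-labda-8(17),13-dien-15-oate
Product: 19 allyl (13Z)-3-oxo-18,19-dinor-5β-labda-8(17),13-dien-15-oate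
Conditions: 1 M aq. HCl/THF (1:4), rt
Reagents that add atoms: water, O
Why: Acid hydrolysis of a dioxolane; dilute acid at room temperature should leave the 1,1-disubstituted alkene, the enoate geometry and the allyl ester intact.

**Step 14**
Reactants: 19 allyl (13Z)-3-oxo-18,19-dinor-5β-labda-8(17),13-dien-15-oate
Product: 20 allyl (13Z)-18-hydroxy-3-oxo-19-nor-5β-labda-4(18),8(17),13-trien-15-oate (4-hydroxymethylene ketone; enol OH cis to C3=O)
Conditions: NaH (2.5 equiv), HCO2CH2CH=CH2 (5 equiv), CH2=CHCH2OH (cat.), THF, 0 °C → rt; then 1 M aq. HCl to pH 4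
Reagents that add atoms: allyl formate, O=COCC=C
Why: Claisen-type formylation under thermodynamic control; a cis-fused 3-ketone enolises toward C4 (as A/B-cis 3-keto steroids do), so C18 should enter at C4 and not at C2. Allyl formate is used so that the alkoxide it releases matches the ester and any transesterification is degenerate.

**Step 15**
Reactants: 20 allyl (13Z)-18-hydroxy-3-oxo-19-nor-5β-labda-4(18),8(17),13-trien-15-oate
Product: 21 allyl (13Z)-3,18-dioxo-5β-labda-8(17),13-dien-15-oate (4β-methyl; 4α-formyl)
Conditions: MeI (5 equiv), K2CO3 (3 equiv), acetone, rt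
Reagents that add atoms: iodomethane, CI
Why: C-alkylation of the enolate of a β-keto aldehyde with a soft alkyl iodide (the classical methylation of a hydroxymethylene ketone). The enolate is flat at C4 and its α face is the concave face of the cis-decalin, covered by ring B, so the methyl should enter from the convex β face, cis to H5, making C4 R with the formyl group α. The product has no hydrogen on C4, so the new centre cannot epimerise.

**Step 16**
Reactants: 21 allyl (13Z)-3,18-dioxo-5β-labda-8(17),13-dien-15-oate
Product: 22 allyl (13Z)-18-hydroxy-3-oxo-5β-labda-8(17),13-dien-15-oate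
Conditions: LiAlH(Ot-Bu)3 (1.1 equiv), THF, −78 °C; then aq. NH4Cl
Reagents that add atoms: none
Why: Chemoselective reduction of an aldehyde beside a hindered α-quaternary ketone and a conjugated ester by a bulky reagent that carries a single hydride, so the new alkoxide cannot deliver a second hydride to C3. The low temperature and neutral quench avoid retro-aldol loss of formaldehyde.

**Step 17**
Reactants: 22 allyl (13Z)-18-hydroxy-3-oxo-5β-labda-8(17),13-dien-15-oate
Product: 23 allyl (13Z)-18-acetoxy-3-oxo-5β-labda-8(17),13-dien-15-oate
Conditions: Ac2O, pyridine, 4-(dimethylamino)pyridine (5 mol %), CH2Cl2, 0 °C → rt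
Reagents that add atoms: acetic anhydride, CC(=O)OC(C)=O
Why: Acylation of a primary alcohol under nucleophilic catalysis; C4 bears no hydrogen, so elimination and epimerisation are excluded, and acylation removes the retro-aldol risk.

**Step 18**
Reactants: 23 allyl (13Z)-18-acetoxy-3-oxo-5β-labda-8(17),13-dien-15-oate
Product: 24 (13Z)-18-acetoxy-3-oxo-5β-labda-8(17),13-dien-15-oic acid, (4R,5S,9S,10R)
Conditions: Pd(PPh3)4 (5 mol %), morpholine (5 equiv), THF, rt; then aq. NaH2PO4
Reagents that add atoms: none
Why: Zerovalent palladium ionises the allyl ester to a π-allyl complex that morpholine captures (allyl transfer). The C18 acetate is not allylic and the ketone and alkenes do not react, so the acid is released without acid or hydroxide.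

**Compound list**

1 | pent-4-yn-1-ol | C#CCCCO | starting material
2 | 1-(triphenyl-λ5-phosphanylidene)propan-2-one | CC(=O)C=P(c1ccccc1)(c1ccccc1)c1ccccc1 | starting material
3 | pent-4-ynal | C#CCCC=O | intermediate
4 | (3E)-oct-3-en-7-yn-2-one | CC(=O)/C=C/CCC#C | intermediate
5 | triisopropyl{[(3E)-octa-1,3-dien-7-yn-2-yl]oxy}silane | C=C(O[Si](C(C)C)(C(C)C)C(C)C)/C=C/CCC#C | intermediate
6 | 2-methylprop-2-enal (methacrolein) | CC(=C)C=O | starting material
7 | (1S,2R)-2-(but-3-yn-1-yl)-1-methyl-4-[(triisopropylsilyl)oxy]cyclohex-3-ene-1-carbaldehyde | C#CCC[C@H]2[C@](C)(CCC(O[Si](C(C)C)(C(C)C)C(C)C)=C2)C=O | intermediate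
8 | (2-carboxyethyl)triphenylphosphonium bromide | OC(=O)CC[P+](c1ccccc1)(c1ccccc1)c1ccccc1.[Br-] | starting material
9 | (3Z)-4-{(1R,2R)-2-(but-3-yn-1-yl)-1-methyl-4-[(triisopropylsilyl)oxy]cyclohex-3-en-1-yl}but-3-enoic acid | C#CCC[C@H]2[C@](C)(CCC(O[Si](C(C)C)(C(C)C)C(C)C)=C2)/C=C\CC(=O)O | intermediate
10 | methyl (3Z)-4-{(1R,2R)-2-(but-3-yn-1-yl)-1-methyl-4-[(triisopropylsilyl)oxy]cyclohex-3-en-1-yl}but-3-enoate | C#CCC[C@H]2[C@](C)(CCC(O[Si](C(C)C)(C(C)C)C(C)C)=C2)/C=C\CC(=O)OC | intermediate
11 | methyl (3Z)-4-[(7R,8S)-7-(but-3-yn-1-yl)-8-methyl-1,4-dioxaspiro[4.5]decan-8-yl]but-3-enoate | C#CCC[C@H]2[C@](C)(CCC3(OCCO3)C2)/C=C\CC(=O)OC | intermediate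
12 | methyl (11E)-3,3-(ethylenedioxy)-14,15,16,18,19-pentanor-5β-labda-8(17),11-dien-13-oate | C=C1CC[C@H]2[C@](C)(CCC3(OCCO3)C2)[C@H]1/C=C/C(=O)OC | intermediate
13 | methyl 3,3-(ethylenedioxy)-14,15,16,18,19-pentanor-5β-labd-8(17)-en-13-oate | C=C1CC[C@H]2[C@](C)(CCC3(OCCO3)C2)[C@H]1CCC(=O)OC | intermediate
14 | 3,3-(ethylenedioxy)-14,15,16,18,19-pentanor-5β-labd-8(17)-en-13-al | C=C1CC[C@H]2[C@](C)(CCC3(OCCO3)C2)[C@H]1CCC=O | intermediate
15 | 3,3-(ethylenedioxy)-15,16,18,19-tetranor-5β-labd-8(17)-en-13-yne | C=C1CC[C@H]2[C@](C)(CCC3(OCCO3)C2)[C@H]1CCC#C | intermediate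
16 | lithium acetylide of 15 (lithium on C14) | C=C1CC[C@H]2[C@](C)(CCC3(OCCO3)C2)[C@H]1CCC#C[Li] | intermediate
17 | allyl 3,3-(ethylenedioxy)-16,18,19-trinor-5β-labd-8(17)-en-13-yn-15-oate | C=C1CC[C@H]2[C@](C)(CCC3(OCCO3)C2)[C@H]1CCC#CC(=O)OCC=C | intermediate
18 | allyl (13Z)-3,3-(ethylenedioxy)-18,19-dinor-5β-labda-8(17),13-dien-15-oate | C=C1CC[C@H]2[C@](C)(CCC3(OCCO3)C2)[C@H]1CC/C(C)=C\C(=O)OCC=C | intermediate
19 | allyl (13Z)-3-oxo-18,19-dinor-5β-labda-8(17),13-dien-15-oate | C=C1CC[C@H]2[C@](C)(CCC(=O)C2)[C@H]1CC/C(C)=C\C(=O)OCC=C | intermediate
20 | allyl (13Z)-18-hydroxy-3-oxo-19-nor-5β-labda-4(18),8(17),13-trien-15-oate | C=C1CC[C@H]2[C@](C)(CCC(=O)/C2=C\O)[C@H]1CC/C(C)=C\C(=O)OCC=C | intermediate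
21 | allyl (13Z)-3,18-dioxo-5β-labda-8(17),13-dien-15-oate (4β-methyl, 4α-formyl) | C=C1CC[C@H]2[C@](C)(CCC(=O)[C@@]2(C)C=O)[C@H]1CC/C(C)=C\C(=O)OCC=C | intermediate
22 | allyl (13Z)-18-hydroxy-3-oxo-5β-labda-8(17),13-dien-15-oate | C=C1CC[C@H]2[C@](C)(CCC(=O)[C@@]2(C)CO)[C@H]1CC/C(C)=C\C(=O)OCC=C | intermediate
23 | allyl (13Z)-18-acetoxy-3-oxo-5β-labda-8(17),13-dien-15-oate | C=C1CC[C@H]2[C@](C)(CCC(=O)[C@@]2(C)COC(C)=O)[C@H]1CC/C(C)=C\C(=O)OCC=C | intermediate
24 | (13Z)-18-acetoxy-3-oxo-5β-labda-8(17),13-dien-15-oic acid, (4R,5S,9S,10R) | C=C1CC[C@H]2[C@](C)(CCC(=O)[C@@]2(C)COC(C)=O)[C@H]1CC/C(C)=C\C(=O)O | target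

**Step count.** 18 steps in total; the longest linear sequence is 18 steps, from pent-4-yn-1-ol 1 (compounds 3 and 16 react on in the flask).

**Least certain steps**

*Step 7 (key step).* The most likely failure is slow insertion into the hindered C9=C11 alkene beside quaternary C10. That would leave the vinylpalladium and the palladium hydride free to oligomerise the terminal alkyne or to move the β,γ-alkene into conjugation with the ester before ring closure. The C9 configuration is argued from conformation and not guaranteed. The fallback generates the same C8 vinylpalladium by oxidative addition instead of hydropalladation. From 11, haloboration with 9-iodo-9-borabicyclo[3.3.1]nonane at −20 °C followed by protonolysis with acetic acid should give the 2-iodoalkene, methyl (3Z)-4-[(7R,8S)-7-(3-iodobut-3-en-1-yl)-8-methyl-1,4-dioxaspiro[4.5]decan-8-yl]but-3-enoate F1. An intramolecular Heck reaction of F1 (Pd(OAc)2, PPh3, Ag2CO3, MeCN, 70 °C) then closes ring B 6-exo and eliminates toward C12; no palladium hydride is present at the start and the silver salt removes iodide. This route comes back at 12.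

*Step 3.* The most likely failure is erosion of endo selectivity, because the α-methyl group competes with the complexed formyl group for the endo position; the exo adduct would carry formyl trans to butynyl into the key step. The fallback builds quaternary C10 in two operations.
- From 5, a Diels–Alder reaction with methyl acrylate under the same oxazaborolidine activated by AlBr3 (enantiomer chosen to set C5 as in 7), where the endo rule is dependable, should give the cis ester, methyl cis-2-(but-3-yn-1-yl)-4-[(triisopropylsilyl)oxy]cyclohex-3-ene-1-carboxylate F2.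
- Enolate methylation (LiN(i-Pr)2, 2.2 equiv, THF, −78 °C; MeI, 1.1 equiv) should occur anti to the neighbouring butynyl group and give the ester with methyl trans to butynyl, methyl 2-(but-3-yn-1-yl)-1-methyl-4-[(triisopropylsilyl)oxy]cyclohex-3-ene-1-carboxylate F3.
- Reduction with i-Bu2AlH gives the primary alcohol, [2-(but-3-yn-1-yl)-1-methyl-4-[(triisopropylsilyl)oxy]cyclohex-3-en-1-yl]methanol F4, and buffered Dess–Martin oxidation returns to the route at 7.

*Step 4.* The most likely failure is loss of the carboxylate ylide by elimination of triphenylphosphine before it adds to the neopentyl aldehyde, giving low conversion. The fallback uses a more robust ylide and adjusts the oxidation state afterwards.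
- From 7, the ylide from (3-hydroxypropyl)triphenylphosphonium bromide (NaN(SiMe3)2, 2 equiv) should give the (Z)-homoallylic alcohol, (3Z)-4-{2-(but-3-yn-1-yl)-1-methyl-4-[(triisopropylsilyl)oxy]cyclohex-3-en-1-yl}but-3-en-1-ol F5.
- The conditions of step 6 convert it into the dioxolane alcohol, (3Z)-4-[(7R,8S)-7-(but-3-yn-1-yl)-8-methyl-1,4-dioxaspiro[4.5]decan-8-yl]but-3-en-1-ol F6.
- Dess–Martin oxidation gives the aldehyde, (3Z)-4-[(7R,8S)-7-(but-3-yn-1-yl)-8-methyl-1,4-dioxaspiro[4.5]decan-8-yl]but-3-enal F7, used crude.
- Pinnick oxidation (NaClO2, NaH2PO4, 2-methylbut-2-ene) gives the acid, (3Z)-4-[(7R,8S)-7-(but-3-yn-1-yl)-8-methyl-1,4-dioxaspiro[4.5]decan-8-yl]but-3-enoic acid F8, and Me3SiCHN2 brings the route back at 11.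

*Step 15.* The most likely failure is poor facial selectivity. The cis-decalin enolate can react through a half-chair in which the C10 methyl is axial and screens the β face, so the methyl may enter α; some O-methylation is also possible. The fallback reverses the order in which the two C4 substituents arrive.
- From 20, methylation as before gives the formyl ketone as whichever epimer predominates, 21 or its 4-epimer, allyl (13Z)-3,18-dioxo-4-epi-5β-labda-8(17),13-dien-15-oate F9.
- The crude product is deformylated (aq. K2CO3, THF; retro-Claisen) to the methyl ketone, allyl (13Z)-3-oxo-18-nor-5β-labda-8(17),13-dien-15-oate F10.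
- Thermodynamic silylation (Me3SiCl, NaI, Et3N, MeCN) toward the more substituted C4 gives the enol ether, allyl (13Z)-3-[(trimethylsilyl)oxy]-18-nor-5β-labda-3,8(17),13-trien-15-oate F11.
- A Mukaiyama hydroxymethylation with aqueous formaldehyde and Yb(OTf)3 then brings in C18 from the face that methyl iodide had preferred, and the route is rejoined at 22.

**Further compounds**

F1 | step 7 | methyl (3Z)-4-[(7R,8S)-7-(3-iodobut-3-en-1-yl)-8-methyl-1,4-dioxaspiro[4.5]decan-8-yl]but-3-enoate | C=C(I)CC[C@H]2[C@](C)(CCC3(OCCO3)C2)/C=C\CC(=O)OC
F2 | step 3 | methyl cis-2-(but-3-yn-1-yl)-4-[(triisopropylsilyl)oxy]cyclohex-3-ene-1-carboxylate | C#CCC[C@H]2[C@H](CCC(O[Si](C(C)C)(C(C)C)C(C)C)=C2)C(=O)OC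
F3 | step 3 | methyl 2-(but-3-yn-1-yl)-1-methyl-4-[(triisopropylsilyl)oxy]cyclohex-3-ene-1-carboxylate (methyl trans to butynyl) | C#CCC[C@H]2[C@](C)(CCC(O[Si](C(C)C)(C(C)C)C(C)C)=C2)C(=O)OC
F4 | step 3 | [2-(but-3-yn-1-yl)-1-methyl-4-[(triisopropylsilyl)oxy]cyclohex-3-en-1-yl]methanol | C#CCC[C@H]2[C@](C)(CCC(O[Si](C(C)C)(C(C)C)C(C)C)=C2)CO
F5 | step 4 | (3Z)-4-{2-(but-3-yn-1-yl)-1-methyl-4-[(triisopropylsilyl)oxy]cyclohex-3-en-1-yl}but-3-en-1-ol | C#CCC[C@H]2[C@](C)(CCC(O[Si](C(C)C)(C(C)C)C(C)C)=C2)/C=C\CCO
F6 | step 4 | (3Z)-4-[(7R,8S)-7-(but-3-yn-1-yl)-8-methyl-1,4-dioxaspiro[4.5]decan-8-yl]but-3-en-1-ol | C#CCC[C@H]2[C@](C)(CCC3(OCCO3)C2)/C=C\CCO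
F7 | step 4 | (3Z)-4-[(7R,8S)-7-(but-3-yn-1-yl)-8-methyl-1,4-dioxaspiro[4.5]decan-8-yl]but-3-enal | C#CCC[C@H]2[C@](C)(CCC3(OCCO3)C2)/C=C\CC=O
F8 | step 4 | (3Z)-4-[(7R,8S)-7-(but-3-yn-1-yl)-8-methyl-1,4-dioxaspiro[4.5]decan-8-yl]but-3-enoic acid | C#CCC[C@H]2[C@](C)(CCC3(OCCO3)C2)/C=C\CC(=O)O
F9 | step 15 | allyl (13Z)-3,18-dioxo-4-epi-5β-labda-8(17),13-dien-15-oate (4α-methyl, 4β-formyl) | C=C1CC[C@H]2[C@](C)(CCC(=O)[C@]2(C)C=O)[C@H]1CC/C(C)=C\C(=O)OCC=C
F10 | step 15 | allyl (13Z)-3-oxo-18-nor-5β-labda-8(17),13-dien-15-oate (C4 epimers) | C=C1CC[C@H]2[C@](C)(CCC(=O)C2C)[C@H]1CC/C(C)=C\C(=O)OCC=C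
F11 | step 15 | allyl (13Z)-3-[(trimethylsilyl)oxy]-18-nor-5β-labda-3,8(17),13-trien-15-oate | C=C1CC[C@H]2[C@](C)(CCC(O[Si](C)(C)C)=C2C)[C@H]1CC/C(C)=C\C(=O)OCC=C
A1 | alternative 1 | cis-fused 8-methoxy-4-[(4-methoxybenzyloxy)methyl]-4,10-dimethyloctal-8-en-3-one | C1=C(OC)CC[C@H]2[C@]1(C)CCC(=O)[C@@]2(C)COCc1ccc(OC)cc1
A2 | alternative 2 | methyl cis-fused 8-(tert-butyldimethylsilyloxy)-4,10-dimethyloctal-1-ene-4-carboxylate | CC(C)(C)[Si](C)(C)O[C@H]1CC[C@H]2[C@](C)(C=CC[C@@]2(C)C(=O)OC)C1
A3 | alternative 3 | cis-fused 8,8-(ethylenedioxy)-10-methyl-6,6-bis(phenylsulfonyl)octal-1-en-3-one | C12(OCCO1)CC(S(=O)(=O)c1ccccc1)(S(=O)(=O)c1ccccc1)[C@H]3[C@](C)(C=CC(=O)C3)C2
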